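**Retrosynthetic overview**

1. The target is (−)-pinoresinol mono-prenyl ether. Lignan locants are used: C-7/C-8/C-9 for the half with the 4-hydroxy-3-methoxyphenyl ring, C-7'/C-8'/C-9' for the half with the prenyloxy ring. Ring A is the tetrahydrofuran O-7/C-7/C-8/C-8'/C-9'; ring B is O-7'/C-7'/C-8'/C-8/C-9.
2. Both rings are cut at their CH2–O bonds (C-9–O-7' and C-9'–O-7). This leaves an acyclic (2S,3S)-butane-1,4-diyl bis-mesylate with O-7' as free OH and O-7 and the phenol as silyl ethers.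
3. Enabling feature: in the open chain each benzylic oxygen is 1,4 to the CH2 of the other half (O-7'–C-7'–C-8'–C-8–C-9 and O-7–C-7–C-8–C-8'–C-9'). Each closure is therefore 5-exo-tet at a primary carbon, C-7 and C-7' keep their configuration, and the threo C-8/C-8' pair allows only the cis-fused bicycle with both aryl groups exo.
4. The chain C-9/C-8/C-8'/C-9' is one succinate. Its two carboxyl carbons are carried at the acid oxidation level as N-acyloxazolidinones, which direct two successive Evans syn-aldols (all four stereocentres) and are then reduced to the two CH2 groups.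
5. Order of ring formation: no ring before the last step; rings A and B both close in step 11, which also frees the phenol.

Key step: step 11

Remark: ArS = 4-(tert-butyldimethylsilyloxy)-3-methoxyphenyl, ArP = 3-methoxy-4-(3-methylbut-2-enyloxy)phenyl, Xc = (4R)-4-benzyl-2-oxo-1,3-oxazolidin-3-yl; compounds 4 and 5 are taken as purchased.

**Route**

Step 1
Reactants: 1 vanillin
Product: 2 4-(tert-butyldimethylsilyloxy)-3-methoxybenzaldehyde
Conditions: TBSCl, imidazole, DMF, rt
Reagents that add atoms: tert-butyldimethylsilyl chloride, CC(C)(C)[Si](C)(C)Cl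
Why: Imidazole-mediated O-silylation of the phenol gives the silyl ether that survives the enolate and hydride steps and is removed by fluoride in the last step.

Step 2
Reactants: 1 vanillin
Product: 3 3-methoxy-4-(3-methylbut-2-enyloxy)benzaldehyde
Conditions: prenyl bromide, K2CO3, DMF, rt
Reagents that add atoms: prenyl bromide (1-bromo-3-methylbut-2-ene), CC(C)=CCBr
Why: Williamson etherification of the phenoxide with the primary allylic bromide installs the prenyl ether, which should tolerate every later reagent because the route uses no protic acid, no hydrogenation and no electrophilic oxidant.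

Step 3
Reactants: 4 4-tert-butoxy-4-oxobutanoic acid; 5 (4R)-4-benzyl-1,3-oxazolidin-2-one
Product: 6 tert-butyl 4-[(4R)-4-benzyl-2-oxo-1,3-oxazolidin-3-yl]-4-oxobutanoate
Conditions: DCC, DMAP (cat.), CH2Cl2, 0 °C → rt
Reagents that add atoms: none
Why: Steglich-type N-acylation (carbodiimide activation, acyl transfer through the acylpyridinium) joins the auxiliary to the free acid end while the tert-butyl ester end stays untouched.

Step 4
Reactants: 6 tert-butyl 4-Xc-4-oxobutanoate; 2 ArS-CHO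
Product: 9 tert-butyl (3R,4R)-3-(Xc-carbonyl)-4-hydroxy-4-ArS-butanoate (syn aldol), via dibutylboron Z-enolate 7 (not isolated), via O-dibutylboryl aldolate 8 (not isolated)
Conditions: Bu2BOTf, i-Pr2NEt, CH2Cl2, −78 → 0 °C; then 2, −78 → 0 °C; pH 7 buffer, MeOH, 30% H2O2, 0 °C
Reagents that add atoms: none
Why: Evans syn-aldol: soft enolisation gives only the Z-boron enolate of the imide (the tert-butyl ester is not enolised), and the Zimmerman–Traxler chair on the enolate face opposite the auxiliary benzyl group sets C-8 and C-7 as the (3R,4R)-syn pair, the bulky ester keeping the new hydroxyl from lactonising.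

Step 5
Reactants: 9 syn aldol
Product: 10 tert-butyl (3R,4R)-3-(Xc-carbonyl)-4-(tert-butyldimethylsilyloxy)-4-ArS-butanoate
Conditions: TBSOTf, 2,6-lutidine, CH2Cl2, −78 → 0 °C
Reagents that add atoms: tert-butyldimethylsilyl trifluoromethanesulfonate, CC(C)(C)[Si](C)(C)OS(=O)(=O)C(F)(F)F
Why: Silyl triflate silylation of the hindered benzylic hydroxyl under non-nucleophilic base blocks retro-aldol and lactonisation and masks O-7 until the last step.

Step 6
Reactants: 10 silyl ether tert-butyl ester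
Product: 12 (3R,4R)-3-(Xc-carbonyl)-4-(tert-butyldimethylsilyloxy)-4-ArS-butanoic acid, via trimethylsilyl ester 11 (not isolated)
Conditions: TMSOTf, 2,6-lutidine, CH2Cl2, 0 °C; then pH 7 buffer
Reagents that add atoms: none
Why: Silyl-triflate cleavage of the tert-butyl ester (O-silylation, loss of 2-methylpropene) and hydrolysis of the labile silyl ester on work-up should free the acid without protic acid, so the benzylic and aryl silyl ethers are expected to survive.

Step 7
Reactants: 12 acid; 5 (4R)-4-benzyl-1,3-oxazolidin-2-one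
Product: 13 (2R)-1,4-bis-Xc-2-[(R)-(tert-butyldimethylsilyloxy)(ArS)methyl]butane-1,4-dione
Conditions: DCC, DMAP (cat.), CH2Cl2, 0 °C → rt
Reagents that add atoms: none
Why: A second Steglich-type N-acylation at the unhindered CH2CO2H terminus installs the second auxiliary and turns C-9' into an enolisable imide.

Step 8
Reactants: 13 bis-imide; 3 ArP-CHO
Product: 16 (2R,3R)-1,4-bis-Xc-2-[(R)-hydroxy(ArP)methyl]-3-[(R)-(tert-butyldimethylsilyloxy)(ArS)methyl]butane-1,4-dione, via dibutylboron Z-enolate 14 (not isolated), via O-dibutylboryl aldolate 15 (not isolated)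
Conditions: Bu2BOTf, i-Pr2NEt, CH2Cl2, −78 → 0 °C; then 3, −78 → 0 °C; pH 7 buffer, MeOH, 30% H2O2, 0 °C
Reagents that add atoms: none
Why: Second Evans syn-aldol: only the CH2 imide enolises (allylic 1,3-strain protects the α-branched first imide), and the same (R)-auxiliary directs the Zimmerman–Traxler chair to set C-8' and C-7' as the (R,R)-syn pair, so both halves have the same sense and C-8/C-8' come out threo.

Step 9
Reactants: 16 bis-imide aldol
Product: 17 (2S,3S)-2-[(R)-hydroxy(ArP)methyl]-3-[(R)-(tert-butyldimethylsilyloxy)(ArS)methyl]butane-1,4-diol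
Conditions: LiBH4, MeOH, THF, 0 °C → rt
Reagents that add atoms: none
Why: LiBH4 reductive cleavage of both N-acyloxazolidinones gives the two primary alcohols C-9 and C-9' (any lactone formed from the free hydroxyl and the neighbouring imide is reduced to the same triol) and releases the auxiliary for recovery.

Step 10
Reactants: 17 triol
Product: 18 (2S,3S)-2-[(R)-hydroxy(ArP)methyl]-3-[(R)-(tert-butyldimethylsilyloxy)(ArS)methyl]butane-1,4-diyl dimethanesulfonate
Conditions: MsCl (2.1 equiv, one portion), Et3N, CH2Cl2, −40 °C; crude product used at once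
Reagents that add atoms: methanesulfonyl chloride, CS(=O)(=O)Cl
Why: Chemoselective sulfonylation of the two unhindered primary hydroxyls over the hindered secondary benzylic one at low temperature, with both CH2OH groups sulfonylated quickly so that no hydroxy mesylate has time to etherify.

Step 11
Reactants: 18 bis-mesylate
Product: 19 4-[(1R,3aS,4R,6aS)-4-ArP-tetrahydro-1H,3H-furo[3,4-c]furan-1-yl]-2-methoxyphenol (target)
Conditions: n-Bu4NF (4 equiv), THF (0.01 M), 0 → 40 °C
Reagents that add atoms: none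
Why: Fluoride cleaves the aryl and the C-7 benzylic silyl ethers; the tetrabutylammonium alkoxide at O-7 displaces the C-9' mesylate and, in the same basic fluoride medium, the free O-7' hydroxyl displaces the C-9 mesylate, each by intramolecular SN2 at a primary carbon. The closest known reaction types are the intramolecular Williamson etherification of 1,4-hydroxy sulfonates (the sulfonate-mediated cyclisation of lignan 1,4-diols to furofurans) and fluoride-triggered desilylative cycloetherification. Ring A (O-7, C-7, C-8, C-8', C-9') and ring B (O-7', C-7', C-8', C-8, C-9) both close in the 5-exo-tet mode. No stereocentre is created: the C–O bonds at C-7 and C-7' are never broken, so both benzylic configurations are retained (inversion occurs only at the CH2 carbons), and the (8S,8'S)-threo backbone from the two aldols allows only the cis-fused bicycle with both aryl groups exo. The step needs 5-exo over 4-exo closure (each oxygen could also reach the mesylate on its own side to give an oxetane) and intramolecular over intermolecular O-alkylation by the liberated phenoxide; the first is secured by the 1,4-relationship between each benzylic oxygen and the CH2 of the other half, the second by high dilution and by the phenoxide being unable to reach either CH2 within the same molecule.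

**Compound list**

1 | vanillin (4-hydroxy-3-methoxybenzaldehyde) | O=Cc1ccc(O)c(OC)c1 | starting material
2 | 4-(tert-butyldimethylsilyloxy)-3-methoxybenzaldehyde | O=Cc1ccc(O[Si](C)(C)C(C)(C)C)c(OC)c1 | intermediate
3 | 3-methoxy-4-(3-methylbut-2-enyloxy)benzaldehyde | O=Cc1ccc(OCC=C(C)C)c(OC)c1 | intermediate
4 | 4-tert-butoxy-4-oxobutanoic acid (mono-tert-butyl succinate) | OC(=O)CCC(=O)OC(C)(C)C | starting material
5 | (4R)-4-benzyl-1,3-oxazolidin-2-one | O=C1N[C@H](Cc2ccccc2)CO1 | starting material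
6 | tert-butyl 4-[(4R)-4-benzyl-2-oxo-1,3-oxazolidin-3-yl]-4-oxobutanoate | CC(C)(C)OC(=O)CCC(=O)N1[C@H](Cc2ccccc2)COC1=O | intermediate
7 | dibutylboron (Z)-enolate of 6 | CCCCB(CCCC)O/C(=C\CC(=O)OC(C)(C)C)N1[C@H](Cc2ccccc2)COC1=O | intermediate
8 | O-dibutylboryl aldolate (boron-bound form of 9) | CC(C)(C)OC(=O)C[C@H]([C@@H](OB(CCCC)CCCC)c1ccc(O[Si](C)(C)C(C)(C)C)c(OC)c1)C(=O)N1[C@H](Cc2ccccc2)COC1=O | intermediate
9 | tert-butyl (3R,4R)-3-{[(4R)-4-benzyl-2-oxo-1,3-oxazolidin-3-yl]carbonyl}-4-hydroxy-4-[4-(tert-butyldimethylsilyloxy)-3-methoxyphenyl]butanoate | CC(C)(C)OC(=O)C[C@H]([C@@H](O)c1ccc(O[Si](C)(C)C(C)(C)C)c(OC)c1)C(=O)N1[C@H](Cc2ccccc2)COC1=O | intermediate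
10 | tert-butyl (3R,4R)-3-{[(4R)-4-benzyl-2-oxo-1,3-oxazolidin-3-yl]carbonyl}-4-(tert-butyldimethylsilyloxy)-4-[4-(tert-butyldimethylsilyloxy)-3-methoxyphenyl]butanoate | CC(C)(C)OC(=O)C[C@H]([C@@H](O[Si](C)(C)C(C)(C)C)c1ccc(O[Si](C)(C)C(C)(C)C)c(OC)c1)C(=O)N1[C@H](Cc2ccccc2)COC1=O | intermediate
11 | trimethylsilyl ester of 12 | C[Si](C)(C)OC(=O)C[C@H]([C@@H](O[Si](C)(C)C(C)(C)C)c1ccc(O[Si](C)(C)C(C)(C)C)c(OC)c1)C(=O)N1[C@H](Cc2ccccc2)COC1=O | intermediate
12 | (3R,4R)-3-{[(4R)-4-benzyl-2-oxo-1,3-oxazolidin-3-yl]carbonyl}-4-(tert-butyldimethylsilyloxy)-4-[4-(tert-butyldimethylsilyloxy)-3-methoxyphenyl]butanoic acid | OC(=O)C[C@H]([C@@H](O[Si](C)(C)C(C)(C)C)c1ccc(O[Si](C)(C)C(C)(C)C)c(OC)c1)C(=O)N1[C@H](Cc2ccccc2)COC1=O | intermediate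
13 | (2R)-1,4-bis[(4R)-4-benzyl-2-oxo-1,3-oxazolidin-3-yl]-2-{(R)-(tert-butyldimethylsilyloxy)[4-(tert-butyldimethylsilyloxy)-3-methoxyphenyl]methyl}butane-1,4-dione | O=C(C[C@H]([C@@H](O[Si](C)(C)C(C)(C)C)c1ccc(O[Si](C)(C)C(C)(C)C)c(OC)c1)C(=O)N1[C@H](Cc2ccccc2)COC1=O)N1[C@H](Cc2ccccc2)COC1=O | intermediate
14 | dibutylboron (Z)-enolate of 13 at the CH2 imide | CCCCB(CCCC)O/C(=C\[C@H]([C@@H](O[Si](C)(C)C(C)(C)C)c1ccc(O[Si](C)(C)C(C)(C)C)c(OC)c1)C(=O)N1[C@H](Cc2ccccc2)COC1=O)N1[C@H](Cc2ccccc2)COC1=O | intermediate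
15 | O-dibutylboryl aldolate (boron-bound form of 16) | O=C([C@@H]([C@@H](OB(CCCC)CCCC)c1ccc(OCC=C(C)C)c(OC)c1)[C@H]([C@@H](O[Si](C)(C)C(C)(C)C)c1ccc(O[Si](C)(C)C(C)(C)C)c(OC)c1)C(=O)N1[C@H](Cc2ccccc2)COC1=O)N1[C@H](Cc2ccccc2)COC1=O | intermediate
16 | (2R,3R)-1,4-bis[(4R)-4-benzyl-2-oxo-1,3-oxazolidin-3-yl]-2-{(R)-hydroxy[3-methoxy-4-(3-methylbut-2-enyloxy)phenyl]methyl}-3-{(R)-(tert-butyldimethylsilyloxy)[4-(tert-butyldimethylsilyloxy)-3-methoxyphenyl]methyl}butane-1,4-dione | O=C([C@@H]([C@@H](O)c1ccc(OCC=C(C)C)c(OC)c1)[C@H]([C@@H](O[Si](C)(C)C(C)(C)C)c1ccc(O[Si](C)(C)C(C)(C)C)c(OC)c1)C(=O)N1[C@H](Cc2ccccc2)COC1=O)N1[C@H](Cc2ccccc2)COC1=O | intermediate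
17 | (2S,3S)-2-{(R)-hydroxy[3-methoxy-4-(3-methylbut-2-enyloxy)phenyl]methyl}-3-{(R)-(tert-butyldimethylsilyloxy)[4-(tert-butyldimethylsilyloxy)-3-methoxyphenyl]methyl}butane-1,4-diol | OC[C@@H]([C@@H](O)c1ccc(OCC=C(C)C)c(OC)c1)[C@@H](CO)[C@@H](O[Si](C)(C)C(C)(C)C)c1ccc(O[Si](C)(C)C(C)(C)C)c(OC)c1 | intermediate
18 | 1,4-bis(methanesulfonate) of 17 (both primary hydroxyls) | CS(=O)(=O)OC[C@@H]([C@@H](O)c1ccc(OCC=C(C)C)c(OC)c1)[C@@H](COS(C)(=O)=O)[C@@H](O[Si](C)(C)C(C)(C)C)c1ccc(O[Si](C)(C)C(C)(C)C)c(OC)c1 | intermediate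
19 | 4-[(1R,3aS,4R,6aS)-4-[3-methoxy-4-(3-methylbut-2-enyloxy)phenyl]tetrahydro-1H,3H-furo[3,4-c]furan-1-yl]-2-methoxyphenol | COc1cc([C@@H]2OC[C@@H]3[C@H]2CO[C@H]3c2ccc(OCC=C(C)C)c(OC)c2)ccc1O | target

**Step count**

Total step count: 11. Longest linear sequence: 9 (steps 3 to 11 from 4 and 5; equally step 1 followed by steps 4 to 11 from vanillin).

**Steps most likely to fail, with fallbacks**

Step 11 (key step). What may go wrong: intermolecular O-alkylation by the phenoxide that fluoride liberates first, fluoride substitution at a primary mesylate, or slow closure of ring B because it starts from an un-ionised hydroxyl. Fallback, setting out from 18: NaH (1.1 equiv) in THF at 0 °C would deprotonate the only free hydroxyl while every silyl ether is still in place, and the alkoxide would close ring B by a discrete Williamson etherification to give [(2R,3S,4S)-2-ArP-4-{(R)-(tert-butyldimethylsilyloxy)(ArS)methyl}tetrahydrofuran-3-yl]methyl methanesulfonate F1. Only then would n-Bu4NF in THF close ring A from the O-7 alkoxide and free the phenol, so that the route is rejoined at 19.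

Step 8. What may go wrong: slow or incomplete enolisation of the hindered, β-branched imide, retro-aldol on work-up, or erosion of auxiliary control by the neighbouring C-8 stereocentre. Fallback, setting out from 10 and using a temporary γ-lactone in place of the second auxiliary:
- LiBH4/MeOH in THF would reduce the imide to tert-butyl (3S,4R)-4-(tert-butyldimethylsilyloxy)-3-(hydroxymethyl)-4-ArS-butanoate F2.
- Catalytic KOC(CH3)3 in THF would lactonise it to (4S)-4-[(R)-(tert-butyldimethylsilyloxy)(ArS)methyl]dihydrofuran-2(3H)-one F3, a ring (C-9'(=O)–O–C-9) that is absent from the target.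
- Its enolate (LiN(i-Pr)2, THF, −78 °C) should add to aldehyde 3 trans to the C-8 substituent to give the (3R,4S)-3-[hydroxy(ArP)methyl] lactone F4 as a mixture of carbinol epimers.
- Dess–Martin periodinane would converge both epimers on the (3R,4S)-3-(ArP-carbonyl) β-keto lactone F5.
- Zn(BH4)2 in Et2O at −20 °C (chelation-controlled, syn-selective reduction of an α-substituted β-keto ester) should give the (3R,4S)-3-[(R)-hydroxy(ArP)methyl] lactone F6.
- LiAlH4 in THF at 0 °C would open the temporary lactone to the triol, rejoining the route at 17.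

Step 10. What may go wrong: loss of chemoselectivity between the primary hydroxyls and the free benzylic hydroxyl (over-sulfonylation followed by ionisation of the benzylic mesylate). Fallback, setting out from 16, with O-7' masked before any primary hydroxyl exists: Et3SiOTf/2,6-lutidine would give the O-7' triethylsilyl ether of 16 F7. LiBH4/MeOH would then give (2S,3S)-2-[(R)-(triethylsilyloxy)(ArP)methyl]-3-[(R)-(tert-butyldimethylsilyloxy)(ArS)methyl]butane-1,4-diol F8. MsCl/Et3N, now without any competing secondary hydroxyl, would give its 1,4-bis(methanesulfonate) F9. n-Bu4NF in dilute THF would unmask both benzylic alkoxides and the phenol and close both rings, coming back to the route at 19.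

**Further compounds**

F1 | step 11 | [(2R,3S,4S)-2-[3-methoxy-4-(3-methylbut-2-enyloxy)phenyl]-4-{(R)-(tert-butyldimethylsilyloxy)[4-(tert-butyldimethylsilyloxy)-3-methoxyphenyl]methyl}tetrahydrofuran-3-yl]methyl methanesulfonate | CS(=O)(=O)OC[C@H]1[C@H](c2ccc(OCC=C(C)C)c(OC)c2)OC[C@H]1[C@@H](O[Si](C)(C)C(C)(C)C)c1ccc(O[Si](C)(C)C(C)(C)C)c(OC)c1
F2 | step 8 | tert-butyl (3S,4R)-4-(tert-butyldimethylsilyloxy)-4-[4-(tert-butyldimethylsilyloxy)-3-methoxyphenyl]-3-(hydroxymethyl)butanoate | OC[C@H](CC(=O)OC(C)(C)C)[C@@H](O[Si](C)(C)C(C)(C)C)c1ccc(O[Si](C)(C)C(C)(C)C)c(OC)c1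
F3 | step 8 | (4S)-4-{(R)-(tert-butyldimethylsilyloxy)[4-(tert-butyldimethylsilyloxy)-3-methoxyphenyl]methyl}dihydrofuran-2(3H)-one | O=C1C[C@@H](CO1)[C@@H](O[Si](C)(C)C(C)(C)C)c1ccc(O[Si](C)(C)C(C)(C)C)c(OC)c1
F4 | step 8 | (3R,4S)-3-{hydroxy[3-methoxy-4-(3-methylbut-2-enyloxy)phenyl]methyl}-4-{(R)-(tert-butyldimethylsilyloxy)[4-(tert-butyldimethylsilyloxy)-3-methoxyphenyl]methyl}dihydrofuran-2(3H)-one (carbinol epimers) | O=C1[C@@H](C(O)c2ccc(OCC=C(C)C)c(OC)c2)[C@@H](CO1)[C@@H](O[Si](C)(C)C(C)(C)C)c1ccc(O[Si](C)(C)C(C)(C)C)c(OC)c1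
F5 | step 8 | (3R,4S)-3-[3-methoxy-4-(3-methylbut-2-enyloxy)benzoyl]-4-{(R)-(tert-butyldimethylsilyloxy)[4-(tert-butyldimethylsilyloxy)-3-methoxyphenyl]methyl}dihydrofuran-2(3H)-one | O=C1[C@@H](C(=O)c2ccc(OCC=C(C)C)c(OC)c2)[C@@H](CO1)[C@@H](O[Si](C)(C)C(C)(C)C)c1ccc(O[Si](C)(C)C(C)(C)C)c(OC)c1
F6 | step 8 | (3R,4S)-3-{(R)-hydroxy[3-methoxy-4-(3-methylbut-2-enyloxy)phenyl]methyl}-4-{(R)-(tert-butyldimethylsilyloxy)[4-(tert-butyldimethylsilyloxy)-3-methoxyphenyl]methyl}dihydrofuran-2(3H)-one | O=C1[C@@H]([C@@H](O)c2ccc(OCC=C(C)C)c(OC)c2)[C@@H](CO1)[C@@H](O[Si](C)(C)C(C)(C)C)c1ccc(O[Si](C)(C)C(C)(C)C)c(OC)c1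
F7 | step 10 | O-7' triethylsilyl ether of 16 | O=C([C@@H]([C@@H](O[Si](CC)(CC)CC)c1ccc(OCC=C(C)C)c(OC)c1)[C@H]([C@@H](O[Si](C)(C)C(C)(C)C)c1ccc(O[Si](C)(C)C(C)(C)C)c(OC)c1)C(=O)N1[C@H](Cc2ccccc2)COC1=O)N1[C@H](Cc2ccccc2)COC1=O
F8 | step 10 | (2S,3S)-2-{(R)-(triethylsilyloxy)[3-methoxy-4-(3-methylbut-2-enyloxy)phenyl]methyl}-3-{(R)-(tert-butyldimethylsilyloxy)[4-(tert-butyldimethylsilyloxy)-3-methoxyphenyl]methyl}butane-1,4-diol | OC[C@@H]([C@@H](O[Si](CC)(CC)CC)c1ccc(OCC=C(C)C)c(OC)c1)[C@@H](CO)[C@@H](O[Si](C)(C)C(C)(C)C)c1ccc(O[Si](C)(C)C(C)(C)C)c(OC)c1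
F9 | step 10 | 1,4-bis(methanesulfonate) of F8 | CS(=O)(=O)OC[C@@H]([C@@H](O[Si](CC)(CC)CC)c1ccc(OCC=C(C)C)c(OC)c1)[C@@H](COS(C)(=O)=O)[C@@H](O[Si](C)(C)C(C)(C)C)c1ccc(O[Si](C)(C)C(C)(C)C)c(OC)c1
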